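The earlier runs and the new flask are calculated from invented constants; noise was put on by code.

Reagent in the second phase stands at 1.50 times the starting material in this flask, against 1.05 in the east run and 0.668 in the south-west run, so you reckon with those two charges and a clock you assume the three share.

all flasks: reagent in the second phase 0.147 M
- east: starting material 0.14 M; run made earlier
- south-west: starting material 0.22 M; run made earlier
- flask: starting material 0.098 M; time 6.0 h; volume of the second phase over the first 0.25

| run | time / h | target / % | starting material / % |
|---|---|---|---|
| east | 0.417 | 3.3 | 96.3 |
| east | 1.33 | 18.8 | 82.0 |
| east | 2.00 | 28.5 | 71.4 |
| east | 3.00 | 39.5 | 56.5 |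
| east | 5.00 | 54.3 | 40.5 |
| east | 6.00 | 56.8 | 35.6 |
| south-west | 1.00 | 13.2 | 88.8 |
| south-west | 2.00 | 28.3 | 75.0 |
| south-west | 3.00 | 34.0 | 61.7 |
| south-west | 4.00 | 41.7 | 54.2 |
| south-west | 5.00 | 45.3 | 48.3 |
| south-west | 6.00 | 46.9 | 45.7 |

(each reading ± 1 percentage point)

- target is meant together with its product in the second phase
- in the second phase: reagent in the second phase, product in the second phase; everything else is in the first
- charges count per volume of the first phase; a concentration in a rate is the amount of a species over the volume of its own phase; every rate counts per litre of the first phase
- the earlier runs hold the two phases in the same ratio of volumes as the flask asked about

- amount of target and product in the second phase together at 6.0 h, in percent of the starting material charged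
- part of the starting material charged that has reacted at 6.0 h

Take one step, starting material with reagent one to one, at a rate k times both unspent amounts, and let k depend on the hour in the same way in all three; both runs hold the flask's phase ratio. Integrated, the logarithm of the reagent's fraction left over the starting material's fraction left, divided by the excess of reagent charge over starting charge, equals the integral of k. The readings at 6.00 h give 11.8 /M for east and 12.2 /M for south-west, so you carry their mean, 12.0 /M, as the exposure. In this flask, with starting material the limiting reagent at 0.098 M against 0.147 M, that exposure leaves 29.4%, so 70.6% has reacted. Of the reacted part, target, counted with its product in the second phase, read 88.2% in east and 86.4% in south-west; their mean, 87.3%, gives your estimate of 61.6% for this flask.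

The forecast, holding that “there is an induction period”, gives 69% reacted and 61% of target. The flask gives 70.5% reacted and 62.0% of target.

    reagent in the reaction phase ⇌ reagent in the second phase, rate k1*([reagent in the reaction phase] - [reagent in the second phase]/K1) per volume of the first phase (partition coefficient = 0.680, kL = 0.210 /h)
    starting material + reagent in the reaction phase → target (k = 2.70 /M/h)
    target ⇌ product in the second phase, rate k3*([target] - [product in the second phase]/K3) per volume of the first phase (partition coefficient = 3.10, kL = 0.220 /h)
    target → decomposed product (k = 0.0360 /h)
    target → over-reaction product (k = 0.0140 /h)

Now charge the neighbouring flask with 0.39 M of starting material, the reagent in the second phase held at 0.147 M, so that this reagent is the smaller charge. The exposure 12.0 /M goes into the same equation and leaves 63.6% of the starting material, which means 36.4% reacted and, with the share 87.3%, 31.8% of target. That neighbouring flask gives 35.9% reacted and 30.9% of target, with 64.1% of its starting material left.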